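The route rests on disconnecting C1–C8a of the carbocycle. In the target, the pyran methylene C1 and the C8 hydroxyl lie cis on the neighbouring ring carbons C8a and C8, a 1,3-dioxygen pattern. A (bromomethyl)dimethylsilyl ether on the C8 oxygen of a shikimate enoate closes by 5-exo radical addition to C8a, forming C1–C8a and the C8a stereocentre in one operation; oxidation of silicon later returns C1–OH and C8–OH. The precursor is methyl shikimate with the trans C6/C7 diol locked as a butane-2,3-diacetal and the allylic C8 oxygen silylated. The C7 carbinol, the C6 enone and a C4 alkyne that closes the pyran follow.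

Key step: step 3

Remark 1: ring positions follow the isochromenone (C1, O2, C3, C4, C4a, C5–C8, C8a; side chain C1′–C7′); α is the face that carries the C8 oxygen (and, in the target, C1 and the C7 methyl), β the opposite face.

Remark 2: elimination of the tertiary hydroxyl of protected quinates is known to favour the alkene on the cis-diol side, away from C8a, so the enoate is taken from shikimic acid, which already holds the C4a=C8a alkene and the allylic C8 carbinol in the required configuration. C7 is then cis to C8 in the precursor, which is immaterial because C7 is rebuilt, and the trans C6/C7 diol carries a diacetal where a cis diol would carry an acetonide.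

Remark 3: C4a of 5–16 and 26–28 is drawn α (cis to C1), as expected from hydrogen transfer anti to C1; it becomes sp2 in step 22, so either epimer serves.

Step 1
Reactants: 1 (−)-shikimic acid
Product: 2 methyl 4,5-O-[(2S,3S)-2,3-dimethoxybutane-2,3-diyl]shikimate
Conditions: butane-2,3-dione, HC(OMe)3, CSA (cat.), MeOH, reflux
Reagents that add atoms: methanol, CO; butane-2,3-dione, CC(=O)C(C)=O; trimethyl orthoformate, COC(OC)OC
Why: Fischer esterification and acid-catalysed diacetal formation should occur together; the chair dioxane with two axial (anomeric) methoxy groups forms only on the trans-diequatorial C6/C7 diol, which fixes both acetal centres and leaves the allylic C8 hydroxyl free.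

Step 2
Reactants: 2 methyl 4,5-O-[(2S,3S)-2,3-dimethoxybutane-2,3-diyl]shikimate; 3 (bromomethyl)chlorodimethylsilane
Product: 4 methyl 3-O-[(bromomethyl)dimethylsilyl]-4,5-O-[(2S,3S)-2,3-dimethoxybutane-2,3-diyl]shikimate
Conditions: Et3N, DMAP (cat.), CH2Cl2, 0 °C
Reagents that add atoms: 3 (bromomethyl)chlorodimethylsilane, C[Si](C)(Cl)CBr
Why: Silylation of the only free hydroxyl with a chlorosilane and an amine base should be clean and touches no stereocentre.

Step 3
Reactants: 4 methyl 3-O-[(bromomethyl)dimethylsilyl]-4,5-O-[(2S,3S)-2,3-dimethoxybutane-2,3-diyl]shikimate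
Product: 5 cis-fused oxasilolane ester (C1 on C8a α; C4a ester α)
Conditions: Bu3SnH (slow addition), AIBN (cat.), PhH (0.01 M), reflux
Reagents that add atoms: none
Why: The tributyltin radical abstracts bromine to give a nucleophilic α-silyl methyl radical that adds to C8a, the electron-poor β-carbon of the enoate, and the ester-stabilised C4a radical then takes hydrogen from Bu3SnH. This is the known radical cyclisation of (bromomethyl)dimethylsilyl ethers of cyclic allylic alcohols. The oxasilolane ring closes 5-exo-trig. The three-atom O–Si–CH2 tether can reach only the alkene face that carries the C8 oxygen, so the ring is cis-fused and C8a is set with C1 cis to O8; the C4a centre, set by hydrogen transfer anti to C1, is erased later. The step needs 5-exo over 6-endo closure and cyclisation faster than direct reduction: the first is secured by polarity matching at the β-carbon and the ester-stabilised product radical, the second by slow stannane addition at high dilution.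

Step 4
Reactants: 5 cis-fused oxasilolane ester
Product: 7 hydroxy lactone (cis γ-lactone C1–O–C4(=O); 8α-OH; 6β,7α-diacetal), via diol ester 6 (not isolated)
Conditions: KF, KHCO3, 30% H2O2, THF/MeOH, rt; then PPTS (cat.), PhMe, 60 °C
Reagents that add atoms: hydrogen peroxide, OO
Why: Tamao–Fleming oxidation of the cyclic alkoxysilane should replace C–Si by C–OH with retention and free O8, and the γ-hydroxy ester then lactonises under acid catalysis, masking C1–O and C4 in one group.

Step 5
Reactants: 7 hydroxy lactone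
Product: 8 8α-benzoate of the hydroxy lactone
Conditions: BzCl, pyridine, DMAP (cat.), CH2Cl2, rt
Reagents that add atoms: benzoyl chloride, O=C(Cl)c1ccccc1
Why: DMAP-catalysed acylation of the single free hydroxyl should proceed without affecting lactone or diacetal.

Step 6
Reactants: 8 8α-benzoate of the hydroxy lactone
Product: 9 6β,7α-diol 8α-benzoate lactone
Conditions: TFA/H2O (9:1), CH2Cl2, 0 °C → rt
Reagents that add atoms: none
Why: Aqueous-acid hydrolysis should remove the diacetal while lactone and benzoate are stable and acyl migration is slow under acid.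

Step 7
Reactants: 9 6β,7α-diol 8α-benzoate lactone
Product: 10 6β-silyl ether (6β-OTBS; 7α-OH; 8α-OBz)
Conditions: TBSCl, imidazole, DMF, 0 °C
Reagents that add atoms: tert-butyldimethylsilyl chloride, CC(C)(C)[Si](C)(C)Cl
Why: Kinetic silylation should select the C6 hydroxyl next to the C5 methylene over the C7 hydroxyl, which is flanked by two oxygenated carbons.

Step 8
Reactants: 10 6β-silyl ether
Product: 11 C7 ketone
Conditions: Dess–Martin periodinane, NaHCO3, CH2Cl2, rt
Reagents that add atoms: none
Why: Dess–Martin oxidation of the remaining secondary alcohol under buffered conditions should not epimerise C8 or C6.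

Step 9
Reactants: 11 C7 ketone
Product: 12 C7 exo-methylene compound
Conditions: Zn, CH2Br2, TiCl4, THF/CH2Cl2, 0 °C → rt
Reagents that add atoms: dibromomethane, BrCBr
Why: Takai–Lombardo methylenation is non-basic, so the α-centres C8 and C6 should not enolise, and it leaves lactone and benzoate untouched.

Step 10
Reactants: 12 C7 exo-methylene compound
Product: 13 tertiary alcohol (7β-OH; 7α-CH3)
Conditions: Mn(dpm)3 (cat.), PhSiH3, O2 (1 atm), i-PrOH/CH2Cl2, 0 °C → rt
Reagents that add atoms: dioxygen, O=O
Why: Mukaiyama hydration (hydrogen-atom transfer to the methylene, then capture of the tertiary C7 radical by O2) should give the Markovnikov alcohol with oxygen on the β face, away from the C8 benzoate and the C1 methylene on the α face, so the methyl ends cis to O8.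

Step 11
Reactants: 13 tertiary alcohol
Product: 14 lactol triol (anomeric mixture; 8α-OH freed)
Conditions: i-Bu2AlH (excess), CH2Cl2, −78 °C; aq. potassium sodium tartrate
Reagents that add atoms: none
Why: Low-temperature hydride reduction should stop at the lactol aluminate and cleave the benzoate reductively in the same operation; the new anomeric centre is a mixture of no consequence.

Step 12
Reactants: 14 lactol triol
Product: 15 alkyne triol (4a-ethynyl; C1–OH; 8α-OH; 7β-OH; 6β-OTBS)
Conditions: dimethyl (1-diazo-2-oxopropyl)phosphonate, K2CO3, MeOH, 0 °C → rt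
Reagents that add atoms: dimethyl (1-diazo-2-oxopropyl)phosphonate, COP(=O)(OC)C(=[N+]=[N-])C(C)=O
Why: Seyferth–Gilbert homologation with the Ohira–Bestmann reagent should act on the open hydroxy-aldehyde form of the lactol, adding C3 and unmasking the C1 hydroxyl.

Step 13
Reactants: 15 alkyne triol
Product: 16 alkyne acetonide (C1,O8-isopropylidene)
Conditions: Me2C(OMe)2, PPTS (cat.), CH2Cl2, rt
Reagents that add atoms: 2,2-dimethoxypropane, COC(C)(C)OC
Why: Acetonide formation under thermodynamic control should bridge only the cis 1,3-diol C1–OH/C8–OH, because the C7 and C8 hydroxyls are trans-diaxial and O6 is silylated.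

Step 14
Reactants: 17 L-allo-isoleucine
Product: 18 (2S,3R)-2-hydroxy-3-methylpentanoic acid
Conditions: NaNO2, 1 M H2SO4, 0 °C → rt
Reagents that add atoms: water, O
Why: Diazotisation of the α-amino acid should give the hydroxy acid with overall retention (the carboxylate displaces N2 to an α-lactone that water reopens), which sets C4′ (S) beside the existing C5′ (R).

Step 15
Reactants: 18 (2S,3R)-2-hydroxy-3-methylpentanoic acid
Product: 19 (2S,3R)-2-hydroxy-N-methoxy-N,3-dimethylpentanamide
Conditions: MeNHOMe·HCl, EDC·HCl, HOBt, N-methylmorpholine, CH2Cl2, 0 °C → rt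
Reagents that add atoms: N,O-dimethylhydroxylamine hydrochloride, CNOC.Cl
Why: Carbodiimide amide coupling should give the Weinreb amide, since the amine is far more nucleophilic than the hindered secondary hydroxyl.

Step 16
Reactants: 19 (2S,3R)-2-hydroxy-N-methoxy-N,3-dimethylpentanamide
Product: 20 (4S,5R)-4-hydroxy-5-methyl-1-(trimethylsilyl)hept-1-yn-3-one
Conditions: LiC≡CSiMe3 (3 equiv), THF, −78 → 0 °C; aq. NH4Cl
Reagents that add atoms: lithium (trimethylsilyl)acetylide, [Li]C#C[Si](C)(C)C
Why: Weinreb ketone synthesis should stop at the ynone because the chelated tetrahedral adduct survives until work-up; one equivalent of acetylide is spent on the hydroxyl.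

Step 17
Reactants: 20 (4S,5R)-4-hydroxy-5-methyl-1-(trimethylsilyl)hept-1-yn-3-one
Product: 22 (3R,4S,5R)-3,5-dimethylhept-1-yne-3,4-diol, via silylalkyne diol 21 (not isolated)
Conditions: MeMgBr (3.5 equiv), THF, −78 → −20 °C; then MeOH, K2CO3, rt
Reagents that add atoms: methylmagnesium bromide, C[Mg]Br
Why: Chelation-controlled Grignard addition should set C3′ (R), because the magnesium alkoxide at O4′ and the ketone oxygen form a five-membered chelate and methyl enters from the face of the C4′ hydrogen; methanolic carbonate then cleaves the alkynylsilane.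

Step 18
Reactants: 22 (3R,4S,5R)-3,5-dimethylhept-1-yne-3,4-diol
Product: 23 (4R,5S)-5-[(2R)-butan-2-yl]-4-ethynyl-2,2,4-trimethyl-1,3-dioxolane
Conditions: Me2C(OMe)2, PPTS (cat.), CH2Cl2, rt
Reagents that add atoms: 2,2-dimethoxypropane, COC(C)(C)OC
Why: Acid-catalysed transacetalisation should close the five-membered acetonide on the vicinal diol without touching a stereocentre.

Step 19
Reactants: 23 (4R,5S)-5-[(2R)-butan-2-yl]-4-ethynyl-2,2,4-trimethyl-1,3-dioxolane
Product: 25 (4R,5S)-5-[(2R)-butan-2-yl]-4-[(E)-2-iodoethenyl]-2,2,4-trimethyl-1,3-dioxolane, via alkenylzirconocene 24 (not isolated)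
Conditions: Cp2Zr(H)Cl, THF, rt; then I2, 0 °C
Reagents that add atoms: iodine, II
Why: Hydrozirconation should add syn with zirconium at the terminal carbon, and iodinolysis with retention then gives the (E)-iodoalkene.

Step 20
Reactants: 16 alkyne acetonide; 25 (E)-iodoalkene acetonide
Product: 26 protected enyne (C3–C1′ bond formed)
Conditions: Pd(PPh3)4 (cat.), CuI (cat.), Et3N, THF, rt
Reagents that add atoms: 25 (E)-iodoalkene acetonide, CC[C@@H](C)[C@@H]1OC(C)(C)O[C@]1(C)/C=C/I
Why: Sonogashira coupling of a terminal alkyne with an alkenyl iodide should proceed with retention of the E geometry and tolerates the free tertiary hydroxyl.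

Step 21
Reactants: 26 protected enyne
Product: 27 C6 alcohol (6β-OH; 7β-OH)
Conditions: Bu4NF, THF, 0 °C → rt
Reagents that add atoms: none
Why: Fluoride desilylation should free the C6 hydroxyl while both acetonides and the enyne are inert.

Step 22
Reactants: 27 C6 alcohol
Product: 29 protected ynenone (C6 ketone; C4a=C5), via saturated ketone 28 (not isolated)
Conditions: IBX (4 equiv), DMSO, rt then 70 °C
Reagents that add atoms: none
Why: IBX oxidation of the secondary alcohol (without glycol cleavage) followed by IBX dehydrogenation through the enol should give the enone, and because C7 is quaternary the ketone can enolise only toward C5, so the new double bond must be C4a=C5.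

Step 23
Reactants: 29 protected ynenone
Product: 31 CNP0291643.7, via pentaol ynenone 30 (not isolated)
Conditions: AcOH/THF/H2O (3:1:1), 40 °C; then DABCO (cat.), CHCl3, rt
Reagents that add atoms: none
Why: Acid hydrolysis of both acetonides should free the C1 hydroxyl, which adds to the alkyne terminus C3 (the δ-carbon of the ynenone) in a 6-endo-dig oxa-Michael 1,6-addition, and protonation at C4 gives the conjugated pyran; attack at C4 would oppose the polarisation of the enynone.

Compound list

1 | (−)-shikimic acid | O=C(O)C1=C[C@@H](O)[C@@H](O)[C@H](O)C1 | starting material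
2 | methyl 4,5-O-[(2S,3S)-2,3-dimethoxybutane-2,3-diyl]shikimate (free allylic 8α-OH) | COC(=O)C1=C[C@@H](O)[C@H]2O[C@](C)(OC)[C@@](C)(OC)O[C@@H]2C1 | intermediate
3 | (bromomethyl)chlorodimethylsilane | C[Si](C)(Cl)CBr | starting material
4 | methyl 3-O-[(bromomethyl)dimethylsilyl]-4,5-O-[(2S,3S)-2,3-dimethoxybutane-2,3-diyl]shikimate (radical precursor) | COC(=O)C1=C[C@@H](O[Si](C)(C)CBr)[C@H]2O[C@](C)(OC)[C@@](C)(OC)O[C@@H]2C1 | intermediate
5 | cis-fused oxasilolane ester: C1 on C8a α, joined through SiMe2 to O8 (α); methyl ester on C4a α; 6β,7α-diacetal | COC(=O)[C@@H]1C[C@H]2O[C@](C)(OC)[C@@](C)(OC)O[C@@H]2[C@@H]2O[Si](C)(C)C[C@H]12 | intermediate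
6 | diol ester: 8α-OH, 8a-α-hydroxymethyl, 4a-α-methyl ester, 6β,7α-diacetal | COC(=O)[C@@H]1C[C@H]2O[C@](C)(OC)[C@@](C)(OC)O[C@@H]2[C@H](O)[C@@H]1CO | intermediate
7 | hydroxy lactone: cis-fused γ-lactone C1–O–C4(=O) across C8a/C4a, 8α-OH, 6β,7α-diacetal | O=C1OC[C@H]2[C@@H](O)[C@H]3O[C@](C)(OC)[C@@](C)(OC)O[C@@H]3C[C@@H]12 | intermediate
8 | 8α-benzoate of 7 | O=C1OC[C@H]2[C@@H](OC(=O)c4ccccc4)[C@H]3O[C@](C)(OC)[C@@](C)(OC)O[C@@H]3C[C@@H]12 | intermediate
9 | lactone with 6β-OH, 7α-OH, 8α-OBz | O=C1OC[C@H]2[C@@H](OC(=O)c3ccccc3)[C@@H](O)[C@H](O)C[C@@H]12 | intermediate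
10 | lactone with 6β-OTBS, 7α-OH, 8α-OBz | O=C1OC[C@H]2[C@@H](OC(=O)c3ccccc3)[C@@H](O)[C@H](O[Si](C)(C)C(C)(C)C)C[C@@H]12 | intermediate
11 | C7 ketone: lactone with 6β-OTBS, 8α-OBz | O=C1OC[C@H]2[C@@H](OC(=O)c3ccccc3)C(=O)[C@H](O[Si](C)(C)C(C)(C)C)C[C@@H]12 | intermediate
12 | C7 exo-methylene lactone with 6β-OTBS, 8α-OBz | O=C1OC[C@H]2[C@@H](OC(=O)c3ccccc3)C(=C)[C@H](O[Si](C)(C)C(C)(C)C)C[C@@H]12 | intermediate
13 | tertiary alcohol: lactone with 7β-OH, 7α-CH3, 6β-OTBS, 8α-OBz | O=C1OC[C@H]2[C@@H](OC(=O)c3ccccc3)[C@](C)(O)[C@H](O[Si](C)(C)C(C)(C)C)C[C@@H]12 | intermediate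
14 | lactol triol: cis-fused lactol (anomeric centre unassigned), 8α-OH, 7β-OH, 7α-CH3, 6β-OTBS | OC1OC[C@H]2[C@@H](O)[C@](C)(O)[C@H](O[Si](C)(C)C(C)(C)C)C[C@@H]12 | intermediate
15 | alkyne triol: 4a-α-ethynyl, 8a-α-CH2OH, 8α-OH, 7β-OH, 7α-CH3, 6β-OTBS cyclohexane | C#C[C@@H]1C[C@@H](O[Si](C)(C)C(C)(C)C)[C@@](C)(O)[C@H](O)[C@@H]1CO | intermediate
16 | alkyne acetonide: C1,O8-isopropylidene acetal of 15 | C#C[C@@H]1C[C@@H](O[Si](C)(C)C(C)(C)C)[C@@](C)(O)[C@@H]2OC(C)(C)OC[C@H]12 | intermediate
17 | L-allo-isoleucine | CC[C@@H](C)[C@H](N)C(=O)O | starting material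
18 | (2S,3R)-2-hydroxy-3-methylpentanoic acid | CC[C@@H](C)[C@H](O)C(=O)O | intermediate
19 | (2S,3R)-2-hydroxy-N-methoxy-N,3-dimethylpentanamide | CC[C@@H](C)[C@H](O)C(=O)N(C)OC | intermediate
20 | (4S,5R)-4-hydroxy-5-methyl-1-(trimethylsilyl)hept-1-yn-3-one | CC[C@@H](C)[C@H](O)C(=O)C#C[Si](C)(C)C | intermediate
21 | (3R,4S,5R)-3,5-dimethyl-1-(trimethylsilyl)hept-1-yne-3,4-diol | CC[C@@H](C)[C@H](O)[C@](C)(O)C#C[Si](C)(C)C | intermediate
22 | (3R,4S,5R)-3,5-dimethylhept-1-yne-3,4-diol | CC[C@@H](C)[C@H](O)[C@](C)(O)C#C | intermediate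
23 | (4R,5S)-5-[(2R)-butan-2-yl]-4-ethynyl-2,2,4-trimethyl-1,3-dioxolane | CC[C@@H](C)[C@@H]1OC(C)(C)O[C@]1(C)C#C | intermediate
24 | (E)-alkenyl(chloro)zirconocene from 23, zirconium on the terminal carbon | CC[C@@H](C)[C@@H]1OC(C)(C)O[C@]1(C)/C=C/[Zr](Cl)(C2C=CC=C2)C2C=CC=C2 | intermediate
25 | (4R,5S)-5-[(2R)-butan-2-yl]-4-[(E)-2-iodoethenyl]-2,2,4-trimethyl-1,3-dioxolane | CC[C@@H](C)[C@@H]1OC(C)(C)O[C@]1(C)/C=C/I | intermediate
26 | protected enyne: 16 joined at the alkyne terminus C3 to C1′ of the (E)-alkenyl dioxolane | CC[C@@H](C)[C@@H]1OC(C)(C)O[C@]1(C)/C=C/C#C[C@@H]1C[C@@H](O[Si](C)(C)C(C)(C)C)[C@@](C)(O)[C@@H]2OC(C)(C)OC[C@H]12 | intermediate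
27 | C6 alcohol: 26 without the silyl group (6β-OH, 7β-OH) | CC[C@@H](C)[C@@H]1OC(C)(C)O[C@]1(C)/C=C/C#C[C@@H]1C[C@@H](O)[C@@](C)(O)[C@@H]2OC(C)(C)OC[C@H]12 | intermediate
28 | saturated C6 ketone of 27 | CC[C@@H](C)[C@@H]1OC(C)(C)O[C@]1(C)/C=C/C#C[C@@H]1CC(=O)[C@@](C)(O)[C@@H]2OC(C)(C)OC[C@H]12 | intermediate
29 | protected ynenone: C6 ketone, C4a=C5, C4≡C3, both acetonides | CC[C@@H](C)[C@@H]1OC(C)(C)O[C@]1(C)/C=C/C#CC1=CC(=O)[C@@](C)(O)[C@@H]2OC(C)(C)OC[C@H]12 | intermediate
30 | pentaol ynenone (29 without acetonides) | CC[C@@H](C)[C@H](O)[C@](C)(O)/C=C/C#CC1=CC(=O)[C@@](C)(O)[C@H](O)[C@@H]1CO | intermediate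
31 | CNP0291643.7, (7S,8R,8aS)-3-[(1E,3R,4S,5R)-3,4-dihydroxy-3,5-dimethylhept-1-en-1-yl]-7,8-dihydroxy-7-methyl-8,8a-dihydro-1H-isochromen-6(7H)-one | CC[C@@H](C)[C@H](O)[C@](C)(O)/C=C/C1=CC2=CC(=O)[C@@](C)(O)[C@H](O)[C@@H]2CO1 | target

Total step count: 23 (17 on the core line, 6 for the side-chain iodide).
Longest linear sequence: 17 steps (steps 1–13 and 20–23, from shikimic acid).

Steps most likely to fail

Step 10. The C7 radical may capture oxygen on both faces, which would give a mixture of C7 epimers. The fallback delivers the oxygen under direction of the C6 hydroxyl. It sets out from 12, which would be desilylated (HF·pyridine, THF) to the allylic alcohol F1 and epoxidised with VO(acac)2/t-BuOOH syn to the C6 hydroxyl to give the spiro-epoxide F2. The epoxide would be opened at its methylene carbon with LiI/AcOH to the iodohydrin F3 and reduced with Bu3SnH/AIBN to the diol F4. Silylation of the secondary C6 hydroxyl (TBSCl, imidazole) would bring the sequence back to the route at 13.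

Step 22. The one-pot sequence may stall at the saturated ketone, or the hot oxidant may erode the enyne and the acetonides. The fallback separates the two oxidations. It sets out from 27, which would be oxidised with Dess–Martin periodinane to isolated 28 and then treated with Me3SiOTf/Et3N to give the bis-silyl compound F5 (silyl enol ether C5=C6, O7 silylated). Saegusa–Ito oxidation with Pd(OAc)2 in MeCN would give the O7-silylated ynenone F6. F6 would be carried through the conditions of step 23, where the acid also removes the silyl ether, so the fallback returns to the route at 31.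

Step 23. The freed C1 hydroxyl may fail to add to C3 or may close onto C4, and prolonged acid may ionise the allylic C3′ carbinol. The fallback first raises C3 to the carbonyl oxidation level. It sets out from 29, to which pyrrolidine would add at C3 (1,6-addition) to give the dienaminone F7. Aqueous acetic acid would then remove both acetonides and let the C1 hydroxyl displace pyrrolidine at C3 by addition–elimination, which returns to the route at 31.

Further compounds

F1 | step 10 | allylic alcohol: C7 exo-methylene lactone with 6β-OH, 8α-OBz | O=C1OC[C@H]2[C@@H](OC(=O)c3ccccc3)C(=C)[C@H](O)C[C@@H]12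
F2 | step 10 | spiro-epoxide: epoxide oxygen on C7 β (syn to 6β-OH), 8α-OBz lactone | O=C1OC[C@H]2[C@@H](OC(=O)c3ccccc3)[C@@]4(CO4)[C@H](O)C[C@@H]12
F3 | step 10 | iodohydrin: 7β-OH, 7α-CH2I, 6β-OH, 8α-OBz lactone | O=C1OC[C@H]2[C@@H](OC(=O)c3ccccc3)[C@](CI)(O)[C@H](O)C[C@@H]12
F4 | step 10 | diol: 7β-OH, 7α-CH3, 6β-OH, 8α-OBz lactone | O=C1OC[C@H]2[C@@H](OC(=O)c3ccccc3)[C@](C)(O)[C@H](O)C[C@@H]12
F5 | step 22 | bis-silyl compound: C5=C6 trimethylsilyl enol ether with O7 trimethylsilyl ether | CC[C@@H](C)[C@@H]1OC(C)(C)O[C@]1(C)/C=C/C#C[C@@H]1C=C(O[Si](C)(C)C)[C@@](C)(O[Si](C)(C)C)[C@@H]2OC(C)(C)OC[C@H]12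
F6 | step 22 | O7-trimethylsilyl ynenone | CC[C@@H](C)[C@@H]1OC(C)(C)O[C@]1(C)/C=C/C#CC1=CC(=O)[C@@](C)(O[Si](C)(C)C)[C@@H]2OC(C)(C)OC[C@H]12
F7 | step 23 | dienaminone: pyrrolidin-1-yl on C3, C3=C4, C4a=C5, C6 ketone, both acetonides | CC[C@@H](C)[C@@H]1OC(C)(C)O[C@]1(C)/C=C/C(=CC1=CC(=O)[C@@](C)(O)[C@@H]2OC(C)(C)OC[C@H]12)N1CCCC1
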